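**Strategy.** Everything rests on cutting ring B, the tetrahydrofuran that carries the free guaiacyl group, into formaldehyde (its O5–C6 unit) and the three-carbon chain C4(benzylic)–C3a–C6a (furo[3,4-c]furan numbering, free guaiacyl group on C4). This chain is stored as a cyclopropane fused to a γ-lactone, the future ring A. A Lewis acid-catalysed (3+2) annulation of this donor–acceptor cyclopropane with formaldehyde forms the C6–C6a and O5–C4 bonds in one operation and, by inversion at C4, turns the endo (cis) aryl group of the cyclopropane into the exo aryl group of the furofuranone. The precursor is an enantioenriched methyl 6-endo-aryl-2-oxo-3-oxabicyclo[3.1.0]hexane-1-carboxylate whose phenol is masked as a sulfonate to keep the opening stereospecific.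

Key step: step 6

Remark: the target is read as the (1R,2S)-erythro 1-arylglycerol 2-aryl ether of a (1R,3aS,4R,6aS)-1,4-diaryl furofuran with both aryl groups exo.
Remark: compounds 6 and 18 are taken as purchasable; in step 4 the ligand antipode is the one that delivers (2S,3S)-7.
Abbreviations: ArTs = 3-methoxy-4-(4-methylphenylsulfonyloxy)phenyl; "core-O" = the 4-[(1R,3aS,4R,6aS)-4-ArTs-tetrahydro-1H,3H-furo[3,4-c]furan-1-yl]-2-methoxyphenoxy group of 17; TBS = tert-butyldimethylsilyl.

**Step 1**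
Reactants: 1 4-bromo-2-methoxyphenol
Product: 2 4-bromo-2-methoxyphenyl 4-methylbenzenesulfonate
Conditions: TsCl, Et3N, DMAP (cat.), CH2Cl2, 0 °C → rt
Reagents that add atoms: 4-methylbenzenesulfonyl chloride, Cc1ccc(cc1)S(Cl)(=O)=O
Why: O-Sulfonylation of the phenol gives a protecting group that is stable to base, hydride and Grignard reagents and that lowers the donor strength of the aryl ring for step 6.

**Step 2**
Reactants: 2 4-bromo-2-methoxyphenyl 4-methylbenzenesulfonate; 3 tert-butyldimethyl(prop-2-yn-1-yloxy)silane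
Product: 4 4-[3-(TBS-oxy)prop-1-yn-1-yl]-2-methoxyphenyl 4-methylbenzenesulfonate
Conditions: Pd(PPh3)2Cl2 (3 mol%), CuI (5 mol%), Et3N, THF, 65 °C
Reagents that add atoms: none
Why: Sonogashira coupling, in which palladium inserts into the aryl–Br bond (the aryl sulfonate is inert to the PPh3 catalyst) and the copper acetylide transmetalates, should give the aryl alkyne.

**Step 3**
Reactants: 4 aryl alkyne
Product: 5 4-[(1Z)-3-(TBS-oxy)prop-1-en-1-yl]-2-methoxyphenyl 4-methylbenzenesulfonate
Conditions: H2 (1 atm), Pd/CaCO3 poisoned with Pb(OAc)2, quinoline, EtOAc, rt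
Reagents that add atoms: none
Why: Lindlar semihydrogenation delivers both hydrogens to one face of the alkyne and stops at the (Z)-alkene, leaving sulfonate and silyl ether untouched.

**Step 4**
Reactants: 5 (Z)-alkene; 6 bis(methoxycarbonyl)(phenyliodonio)methanide (iodonium ylide of dimethyl malonate)
Product: 7 dimethyl (2S,3S)-2-ArTs-3-[(TBS-oxy)methyl]cyclopropane-1,1-dicarboxylate (aryl and CH2OTBS cis)
Conditions: Cu(MeCN)4PF6 (5 mol%), chiral side-arm bis(oxazoline) ligand (6 mol%), 4 Å MS, toluene, 0 °C → rt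
Reagents that add atoms: none
Why: Asymmetric copper–bis(oxazoline) carbene cyclopropanation with the malonate iodonium ylide is a concerted, stereospecific addition that keeps the (Z) geometry (aryl and CH2OTBS cis), while the chiral ligand selects the alkene face and so sets both stereocentres.

**Step 5**
Reactants: 7 cis-cyclopropane diester
Product: 9 methyl (1R,5S,6S)-6-ArTs-2-oxo-3-oxabicyclo[3.1.0]hexane-1-carboxylate (aryl endo), via hydroxy diester 8 (not isolated)
Conditions: Bu4NF (1.1 equiv), THF, 0 °C → rt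
Reagents that add atoms: none
Why: Fluoride desilylation frees the alkoxide, which can reach only the ester on its own face of the cyclopropane and closes the cis-fused γ-lactone (5-exo-trig transesterification), so the former malonate carbon becomes a defined stereocentre and the other two are untouched.

**Step 6**
Reactants: 9 endo-aryl cyclopropane lactone ester
Product: 10 methyl (3aS,4R,6aS)-4-ArTs-1-oxotetrahydro-1H,3H-furo[3,4-c]furan-6a-carboxylate (aryl exo)
Conditions: paraformaldehyde (5 equiv), Sc(OTf)3 (10 mol%), 4 Å MS, ClCH2CH2Cl, 50 °C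
Reagents that add atoms: formaldehyde (from paraformaldehyde), C=O
Why: Sc(OTf)3 chelates the lactone and ester carbonyls on C1 of 9 and polarizes the C1–C6 bond; the oxygen of formaldehyde attacks the benzylic carbon C6 from the side opposite to C1 (SN2-like opening of the intimate ion pair) and the metal-bound malonate-type enolate then adds to the carbon of the O-alkylated oxocarbenium ion, so the O–C(benzylic) and CH2–C(fusion) bonds form in one operation. The closest known reaction is the Lewis acid-catalysed (3+2) annulation of 2-arylcyclopropane-1,1-dicarboxylates with aldehydes to give tetrahydrofurans, used here with formaldehyde and a lactone-fused cyclopropane. The tetrahydrofuran ring (ring B) closes by a 5-(enolexo)-endo-trig aldol-type attack on the oxocarbenium ion, the ring closure inherent to this annulation. The benzylic centre is set by inversion, which moves the aryl group from the endo position of 9 (cis to the lactone CH2) to the exo position of 10 (trans to it), and the new quaternary fusion centre is dictated by the ring, since the OCH2 bridge can only bond on the face the cyclopropane carbon left and a cis-fused bicycle results. The step needs stereospecific opening without a free benzylic cation, which the sulfonate secures by making the aryl ring no better a donor than phenyl so that C6 does not epimerize before capture, while the strain of the endo-substituted, lactone-fused cyclopropane supplies reactivity. It also needs cleavage of C1–C6 and not C1–C5, which follows because only C6 carries a cation-stabilizing group.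

**Step 7**
Reactants: 10 furofuranone ester
Product: 11 (3aS,4R,6aS)-4-ArTs-tetrahydro-1H,3H-furo[3,4-c]furan-1-one
Conditions: LiCl (3 equiv), H2O (2 equiv), DMSO, 130 °C
Reagents that add atoms: none
Why: Krapcho dealkoxycarbonylation, in which chloride demethylates the ester, CO2 is lost and the lactone enolate is protonated on the only face that keeps the bicycle cis-fused, should work because β-elimination of the ring oxygen is disfavoured (its C–O bond lies near the nodal plane of the enolate).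

**Step 8**
Reactants: 11 furofuranone
Product: 12 (3aS,4R,6aS)-4-ArTs-tetrahydro-1H,3H-furo[3,4-c]furan-1-ol (lactol, both C1 epimers)
Conditions: i-Bu2AlH (1.1 equiv), CH2Cl2, −78 °C; aq. potassium sodium tartrate
Reagents that add atoms: none
Why: Partial reduction of the lactone with i-Bu2AlH at −78 °C stops at the aluminium hemiacetal, which gives the lactol on hydrolysis, and the aryl sulfonate is inert.

**Step 9**
Reactants: 1 4-bromo-2-methoxyphenol
Product: 13 (4-bromo-2-methoxyphenoxy)(tert-butyl)dimethylsilane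
Conditions: TBSCl, imidazole, DMF, rt
Reagents that add atoms: tert-butyldimethylsilyl chloride, CC(C)(C)[Si](C)(C)Cl
Why: Imidazole-promoted silylation of the phenol gives an ether that survives Grignard formation and is later removed by fluoride without touching the aryl sulfonate.

**Step 10**
Reactants: 12 lactol; 13 silyl-protected aryl bromide
Product: 15 {(3S,4S,5R)-4-(hydroxymethyl)-5-ArTs-oxolan-3-yl}[4-(TBS-oxy)-3-methoxyphenyl]methanol (both carbinol epimers), via aryl Grignard reagent 14 (not isolated)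
Conditions: 13, Mg, THF, 45 °C; then 12 added to 14 (3 equiv), THF, −20 → 0 °C; aq. NH4Cl
Reagents that add atoms: none
Why: Grignard addition to the open hydroxy aldehyde form of the lactol (one equivalent deprotonates the lactol) gives the benzylic carbinol as an epimer mixture, which is of no consequence because this centre is reset in step 11, and the ring stereocentres are not enolized at low temperature.

**Step 11**
Reactants: 15 diol
Product: 16 (1R,3aS,4R,6aS)-1-[4-(TBS-oxy)-3-methoxyphenyl]-4-ArTs-tetrahydro-1H,3H-furo[3,4-c]furan (both aryl groups exo)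
Conditions: BF3·OEt2 (0.2 equiv), CH2Cl2, −30 → 0 °C
Reagents that add atoms: none
Why: Acid-mediated SN1 cycloetherification, in which the p-silyloxybenzylic alcohol ionizes and the primary hydroxyl captures the cation in a 5-exo closure, should place the aryl group exo because allylic 1,3-strain holds the fusion C–H in the plane of the cation, while the other benzylic ether, on the sulfonate-bearing ring, does not ionize and keeps its configuration.

**Step 12**
Reactants: 16 silyl-protected furofuran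
Product: 17 4-[(1R,3aS,4R,6aS)-4-ArTs-tetrahydro-1H,3H-furo[3,4-c]furan-1-yl]-2-methoxyphenol
Conditions: Bu4NF, THF, 0 °C
Reagents that add atoms: none
Why: Fluoride cleaves the aryl silyl ether selectively at 0 °C, conditions under which aryl sulfonates and the benzylic ethers are stable.

**Step 13**
Reactants: 17 phenol; 18 (4R)-4-benzyl-3-(chloroacetyl)-1,3-oxazolidin-2-one
Product: 19 (4R)-4-benzyl-3-[(core-O)acetyl]-1,3-oxazolidin-2-one
Conditions: K2CO3, NaI (cat.), acetone, rt
Reagents that add atoms: none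
Why: Williamson etherification, in which the phenoxide displaces the halide of the α-halo imide by SN2 with iodide catalysis, should be faster than attack at the imide carbonyls.

**Step 14**
Reactants: 20 vanillin (4-hydroxy-3-methoxybenzaldehyde)
Product: 21 4-formyl-2-methoxyphenyl 4-methylbenzenesulfonate
Conditions: TsCl, Et3N, DMAP (cat.), CH2Cl2, 0 °C → rt
Reagents that add atoms: 4-methylbenzenesulfonyl chloride, Cc1ccc(cc1)S(Cl)(=O)=O
Why: O-Sulfonylation as in step 1 gives an aldehyde whose aryl ring will not stabilize a benzylic cation in step 17 and whose protecting group leaves together with the other sulfonate in step 18.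

**Step 15**
Reactants: 19 aryloxyacetyl imide; 21 sulfonate-protected vanillin
Product: 23 (4R)-4-benzyl-3-[(2R,3S)-3-hydroxy-3-ArTs-2-(core-O)propanoyl]-1,3-oxazolidin-2-one, via boron enolate 22 (not isolated)
Conditions: Bu2BOTf (1.2 equiv), i-Pr2NEt (1.4 equiv), CH2Cl2, −78 → 0 °C; then 21, −78 → 0 °C; pH 7 buffer, MeOH, H2O2
Reagents that add atoms: none
Why: Evans syn aldol reaction, in which the (Z)-boron enolate reacts through a Zimmerman–Traxler chair on the face away from the benzyl group of the (R)-auxiliary, sets C2 (R) and C3 (S) of the propanoyl chain, which is the threo relation of aryloxy and hydroxyl groups.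

**Step 16**
Reactants: 23 aldol adduct
Product: 24 (1S,2S)-1-ArTs-2-(core-O)propane-1,3-diol (threo)
Conditions: LiBH4, THF–H2O, 0 °C
Reagents that add atoms: none
Why: Reductive cleavage of the N-acyl oxazolidinone with LiBH4 gives the primary alcohol and the free auxiliary without epimerization of the α-aryloxy centre, and sulfonates are not reduced.

**Step 17**
Reactants: 24 threo diol
Product: 25 (1R,2S)-1-ArTs-2-(core-O)propane-1,3-diyl bis(4-nitrobenzoate) (erythro)
Conditions: 4-nitrobenzoic acid (3 equiv), PPh3 (3 equiv), DIAD (3 equiv), THF, 0 °C → rt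
Reagents that add atoms: 4-nitrobenzoic acid, OC(=O)c1ccc(cc1)[N+](=O)[O-]
Why: In this Mitsunobu reaction the primary hydroxyl is esterified and the benzylic alkoxyphosphonium is displaced by 4-nitrobenzoate with inversion (SN2, favoured because the sulfonate keeps the aryl ring from stabilizing a cation), which converts (1S) into (1R) and threo into erythro.

**Step 18**
Reactants: 25 erythro bis(4-nitrobenzoate)
Product: 26 4-[(1R,2S)-1,3-dihydroxy-2-{4-[(1R,3aS,4R,6aS)-4-(4-hydroxy-3-methoxyphenyl)tetrahydro-1H,3H-furo[3,4-c]furan-1-yl]-2-methoxyphenoxy}propyl]-2-methoxyphenol (target)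
Conditions: KOH (2 M aq.), 1,4-dioxane, 65 °C; then aq. NH4Cl
Reagents that add atoms: none
Why: Hydroxide cleaves the two 4-nitrobenzoates at the acyl carbon and the two aryl sulfonates at sulfur, so no stereocentre is touched and both hydroxyls and both phenols of the target are released in one operation.

**Compound list**

1 | 4-bromo-2-methoxyphenol | COc1cc(Br)ccc1O | starting material
2 | 4-bromo-2-methoxyphenyl 4-methylbenzenesulfonate | COc1cc(Br)ccc1OS(=O)(=O)c1ccc(C)cc1 | intermediate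
3 | tert-butyldimethyl(prop-2-yn-1-yloxy)silane | C#CCO[Si](C)(C)C(C)(C)C | starting material
4 | 4-[3-(TBS-oxy)prop-1-yn-1-yl]-2-methoxyphenyl 4-methylbenzenesulfonate | COc1cc(C#CCO[Si](C)(C)C(C)(C)C)ccc1OS(=O)(=O)c1ccc(C)cc1 | intermediate
5 | 4-[(1Z)-3-(TBS-oxy)prop-1-en-1-yl]-2-methoxyphenyl 4-methylbenzenesulfonate | COc1cc(/C=C\CO[Si](C)(C)C(C)(C)C)ccc1OS(=O)(=O)c1ccc(C)cc1 | intermediate
6 | bis(methoxycarbonyl)(phenyliodonio)methanide | COC(=O)[C-](C(=O)OC)[I+]c1ccccc1 | starting material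
7 | dimethyl (2S,3S)-2-ArTs-3-[(TBS-oxy)methyl]cyclopropane-1,1-dicarboxylate (cis) | COC(=O)C1(C(=O)OC)[C@H](c2ccc(OS(=O)(=O)c3ccc(C)cc3)c(OC)c2)[C@@H]1CO[Si](C)(C)C(C)(C)C | intermediate
8 | dimethyl (2S,3S)-2-ArTs-3-(hydroxymethyl)cyclopropane-1,1-dicarboxylate (cis) | COC(=O)C1(C(=O)OC)[C@H](c2ccc(OS(=O)(=O)c3ccc(C)cc3)c(OC)c2)[C@@H]1CO | intermediate
9 | methyl (1R,5S,6S)-6-ArTs-2-oxo-3-oxabicyclo[3.1.0]hexane-1-carboxylate (aryl endo) | O=C1OC[C@H]2[C@@H](c3ccc(OS(=O)(=O)c4ccc(C)cc4)c(OC)c3)[C@@]12C(=O)OC | intermediate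
10 | methyl (3aS,4R,6aS)-4-ArTs-1-oxotetrahydro-1H,3H-furo[3,4-c]furan-6a-carboxylate (aryl exo) | O=C1OC[C@@H]2[C@@]1(C(=O)OC)CO[C@H]2c1ccc(OS(=O)(=O)c2ccc(C)cc2)c(OC)c1 | intermediate
11 | (3aS,4R,6aS)-4-ArTs-tetrahydro-1H,3H-furo[3,4-c]furan-1-one | O=C1OC[C@@H]2[C@H]1CO[C@H]2c1ccc(OS(=O)(=O)c2ccc(C)cc2)c(OC)c1 | intermediate
12 | (3aS,4R,6aS)-4-ArTs-tetrahydro-1H,3H-furo[3,4-c]furan-1-ol (lactol, C1 epimers) | OC1OC[C@@H]2[C@H]1CO[C@H]2c1ccc(OS(=O)(=O)c2ccc(C)cc2)c(OC)c1 | intermediate
13 | (4-bromo-2-methoxyphenoxy)(tert-butyl)dimethylsilane | COc1cc(Br)ccc1O[Si](C)(C)C(C)(C)C | intermediate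
14 | [4-(TBS-oxy)-3-methoxyphenyl]magnesium bromide | COc1cc([Mg]Br)ccc1O[Si](C)(C)C(C)(C)C | intermediate
15 | {(3S,4S,5R)-4-(hydroxymethyl)-5-ArTs-oxolan-3-yl}[4-(TBS-oxy)-3-methoxyphenyl]methanol (carbinol epimers) | OC[C@@H]1[C@@H](CO[C@H]1c1ccc(OS(=O)(=O)c2ccc(C)cc2)c(OC)c1)C(O)c1ccc(O[Si](C)(C)C(C)(C)C)c(OC)c1 | intermediate
16 | (1R,3aS,4R,6aS)-1-[4-(TBS-oxy)-3-methoxyphenyl]-4-ArTs-tetrahydro-1H,3H-furo[3,4-c]furan | COc1cc(ccc1O[Si](C)(C)C(C)(C)C)[C@@H]1OC[C@@H]2[C@H]1CO[C@H]2c1ccc(OS(=O)(=O)c2ccc(C)cc2)c(OC)c1 | intermediate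
17 | 4-[(1R,3aS,4R,6aS)-4-ArTs-tetrahydro-1H,3H-furo[3,4-c]furan-1-yl]-2-methoxyphenol | COc1cc(ccc1O)[C@@H]1OC[C@@H]2[C@H]1CO[C@H]2c1ccc(OS(=O)(=O)c2ccc(C)cc2)c(OC)c1 | intermediate
18 | (4R)-4-benzyl-3-(chloroacetyl)-1,3-oxazolidin-2-one | O=C(CCl)N1[C@H](Cc2ccccc2)COC1=O | starting material
19 | (4R)-4-benzyl-3-[(core-O)acetyl]-1,3-oxazolidin-2-one | O=C(COc1ccc(cc1OC)[C@@H]1OC[C@@H]2[C@H]1CO[C@H]2c1ccc(OS(=O)(=O)c2ccc(C)cc2)c(OC)c1)N1[C@H](Cc2ccccc2)COC1=O | intermediate
20 | vanillin | COc1cc(C=O)ccc1O | starting material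
21 | 4-formyl-2-methoxyphenyl 4-methylbenzenesulfonate | COc1cc(C=O)ccc1OS(=O)(=O)c1ccc(C)cc1 | intermediate
22 | dibutylboron (Z)-enolate of 19 | CCCCB(CCCC)O/C(N1[C@H](Cc2ccccc2)COC1=O)=C\Oc1ccc(cc1OC)[C@@H]1OC[C@@H]2[C@H]1CO[C@H]2c1ccc(OS(=O)(=O)c2ccc(C)cc2)c(OC)c1 | intermediate
23 | (4R)-4-benzyl-3-[(2R,3S)-3-hydroxy-3-ArTs-2-(core-O)propanoyl]-1,3-oxazolidin-2-one | COc1cc(ccc1OS(=O)(=O)c1ccc(C)cc1)[C@H](O)[C@H](C(=O)N1[C@H](Cc2ccccc2)COC1=O)Oc1ccc(cc1OC)[C@@H]1OC[C@@H]2[C@H]1CO[C@H]2c1ccc(OS(=O)(=O)c2ccc(C)cc2)c(OC)c1 | intermediate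
24 | (1S,2S)-1-ArTs-2-(core-O)propane-1,3-diol (threo) | COc1cc(ccc1OS(=O)(=O)c1ccc(C)cc1)[C@H](O)[C@H](CO)Oc1ccc(cc1OC)[C@@H]1OC[C@@H]2[C@H]1CO[C@H]2c1ccc(OS(=O)(=O)c2ccc(C)cc2)c(OC)c1 | intermediate
25 | (1R,2S)-1-ArTs-2-(core-O)propane-1,3-diyl bis(4-nitrobenzoate) (erythro) | COc1cc(ccc1OS(=O)(=O)c1ccc(C)cc1)[C@@H](OC(=O)c1ccc(cc1)[N+](=O)[O-])[C@H](COC(=O)c1ccc(cc1)[N+](=O)[O-])Oc1ccc(cc1OC)[C@@H]1OC[C@@H]2[C@H]1CO[C@H]2c1ccc(OS(=O)(=O)c2ccc(C)cc2)c(OC)c1 | intermediate
26 | 4-[(1R,2S)-1,3-dihydroxy-2-{4-[(1R,3aS,4R,6aS)-4-(4-hydroxy-3-methoxyphenyl)tetrahydro-1H,3H-furo[3,4-c]furan-1-yl]-2-methoxyphenoxy}propyl]-2-methoxyphenol | COc1cc([C@@H](O)[C@H](CO)Oc2ccc([C@@H]3OC[C@@H]4[C@H]3CO[C@H]4c3ccc(O)c(OC)c3)cc2OC)ccc1O | target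

**Step count and risks**

Total step count: 18. Longest linear sequence: 16 (steps 1–8, 10–13, 15–18).

Steps most likely to fail:

1. Step 6. The sulfonate-detuned cyclopropane may be captured too slowly by the weakly nucleophilic formaldehyde, so that oligomerization of formaldehyde or isomerization of the cyclopropane to an alkene takes over. The fallback sets out from 9 and returns at 11. Compound 9 would be opened with methanol (Cu(OTf)2 cat., CH2Cl2; SN2-type opening with inversion) to methyl (4S)-4-[(R)-methoxy(ArTs)methyl]-2-oxooxolane-3-carboxylate F1. Dealkoxycarbonylation (LiCl, wet DMSO, 130 °C) would give (4S)-4-[(R)-methoxy(ArTs)methyl]oxolan-2-one F2. C-Trifluoroacetylation (LiN(SiMe3)2, CF3CO2CH2CF3, THF, −78 °C) would give (4S)-4-[(R)-methoxy(ArTs)methyl]-3-(trifluoroacetyl)oxolan-2-one F3, and detrifluoroacetylative diazo transfer (MsN3, Et3N, MeCN) the diazo lactone (4S)-3-diazo-4-[(R)-methoxy(ArTs)methyl]oxolan-2-one F4. Rh2(OAc)4-catalysed 1,5 C–H insertion of the carbenoid into the O-methyl group would then close ring B cis-fused and give 11.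

2. Step 4. Facial discrimination by the copper catalyst on the (Z)-1,2-disubstituted alkene may be insufficient, or cis geometry may be partly lost. The fallback sets out from 5 and returns at 9. Compound 5 would be desilylated (Bu4NF, THF) to 4-[(1Z)-3-hydroxyprop-1-en-1-yl]-2-methoxyphenyl 4-methylbenzenesulfonate F5 and acylated (methyl malonyl chloride, pyridine, CH2Cl2) to (2Z)-3-ArTs-prop-2-en-1-yl methyl propanedioate F6. Diazo transfer (4-acetamidobenzenesulfonyl azide, Et3N, MeCN) would give (2Z)-3-ArTs-prop-2-en-1-yl methyl 2-diazopropanedioate F7. Tethered, stereospecific intramolecular cyclopropanation with a chiral dirhodium carboxamidate, Rh2(4S-MEAZ)4 (dirhodium tetrakis[methyl (4S)-2-oxoazetidine-4-carboxylate]) or its antipode, in CH2Cl2 would give the endo-aryl lactone 9 directly, with crystallization to raise enantiomeric purity if needed.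

3. Step 17. Elimination to an enol ether or partial ionization may compete with clean displacement with inversion at the benzylic carbinol. The fallback sets out from 24 and returns at 26. Compound 24 would be silylated at the primary hydroxyl (TBSCl, imidazole, DMF) to (1S,2S)-3-(TBS-oxy)-1-ArTs-2-(core-O)propan-1-ol F8 and oxidized (Dess–Martin periodinane, NaHCO3, CH2Cl2) to (2S)-3-(TBS-oxy)-1-ArTs-2-(core-O)propan-1-one F9. Chelation-controlled reduction (Zn(BH4)2, Et2O, −20 °C; zinc bridges the ketone and the o-methoxyaryloxy group and hydride adds anti to the CH2OTBS branch) would give the erythro alcohol (1R,2S)-3-(TBS-oxy)-1-ArTs-2-(core-O)propan-1-ol F10. Bu4NF would give (1R,2S)-1-ArTs-2-(core-O)propane-1,3-diol F11, which is hydrolysed with KOH in aqueous 1,4-dioxane as in step 18 to give 26.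

**Further compounds**

F1 | step 6 | methyl (4S)-4-[(R)-methoxy(ArTs)methyl]-2-oxooxolane-3-carboxylate (C3 epimers) | O=C1OC[C@@H]([C@@H](OC)c2ccc(OS(=O)(=O)c3ccc(C)cc3)c(OC)c2)C1C(=O)OC
F2 | step 6 | (4S)-4-[(R)-methoxy(ArTs)methyl]oxolan-2-one | O=C1OC[C@@H]([C@@H](OC)c2ccc(OS(=O)(=O)c3ccc(C)cc3)c(OC)c2)C1
F3 | step 6 | (4S)-4-[(R)-methoxy(ArTs)methyl]-3-(trifluoroacetyl)oxolan-2-one | O=C1OC[C@@H]([C@@H](OC)c2ccc(OS(=O)(=O)c3ccc(C)cc3)c(OC)c2)C1C(=O)C(F)(F)F
F4 | step 6 | (4S)-3-diazo-4-[(R)-methoxy(ArTs)methyl]oxolan-2-one | O=C1OC[C@@H]([C@@H](OC)c2ccc(OS(=O)(=O)c3ccc(C)cc3)c(OC)c2)C1=[N+]=[N-]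
F5 | step 4 | 4-[(1Z)-3-hydroxyprop-1-en-1-yl]-2-methoxyphenyl 4-methylbenzenesulfonate | COc1cc(/C=C\CO)ccc1OS(=O)(=O)c1ccc(C)cc1
F6 | step 4 | (2Z)-3-ArTs-prop-2-en-1-yl methyl propanedioate | COc1cc(/C=C\COC(=O)CC(=O)OC)ccc1OS(=O)(=O)c1ccc(C)cc1
F7 | step 4 | (2Z)-3-ArTs-prop-2-en-1-yl methyl 2-diazopropanedioate | COc1cc(/C=C\COC(=O)C(=[N+]=[N-])C(=O)OC)ccc1OS(=O)(=O)c1ccc(C)cc1
F8 | step 17 | (1S,2S)-3-(TBS-oxy)-1-ArTs-2-(core-O)propan-1-ol | COc1cc(ccc1OS(=O)(=O)c1ccc(C)cc1)[C@H](O)[C@H](CO[Si](C)(C)C(C)(C)C)Oc1ccc(cc1OC)[C@@H]1OC[C@@H]2[C@H]1CO[C@H]2c1ccc(OS(=O)(=O)c2ccc(C)cc2)c(OC)c1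
F9 | step 17 | (2S)-3-(TBS-oxy)-1-ArTs-2-(core-O)propan-1-one | COc1cc(ccc1OS(=O)(=O)c1ccc(C)cc1)C(=O)[C@H](CO[Si](C)(C)C(C)(C)C)Oc1ccc(cc1OC)[C@@H]1OC[C@@H]2[C@H]1CO[C@H]2c1ccc(OS(=O)(=O)c2ccc(C)cc2)c(OC)c1
F10 | step 17 | (1R,2S)-3-(TBS-oxy)-1-ArTs-2-(core-O)propan-1-ol | COc1cc(ccc1OS(=O)(=O)c1ccc(C)cc1)[C@@H](O)[C@H](CO[Si](C)(C)C(C)(C)C)Oc1ccc(cc1OC)[C@@H]1OC[C@@H]2[C@H]1CO[C@H]2c1ccc(OS(=O)(=O)c2ccc(C)cc2)c(OC)c1
F11 | step 17 | (1R,2S)-1-ArTs-2-(core-O)propane-1,3-diol | COc1cc(ccc1OS(=O)(=O)c1ccc(C)cc1)[C@@H](O)[C@H](CO)Oc1ccc(cc1OC)[C@@H]1OC[C@@H]2[C@H]1CO[C@H]2c1ccc(OS(=O)(=O)c2ccc(C)cc2)c(OC)c1
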